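**Retrosynthetic overview**

1. Locants (humulane type): C1–C3 are the three CH–O carbons (C1 next to CMe2), C4 is the C(Me) of the cyclobutane, C5 the cyclobutane CH α to the C6 ketone, C7=C8(Me) the enone, C9 and C10 the other two cyclobutane CH, C11 the CMe2. Ring A is the cyclobutane (C4, C5, C10, C9), ring B the cyclohexenone, ring C the seven-membered ring.
2. The esters come last: 1,3-bis-angelate and 2-acetate from a triol, whose 2,3-cis-diol arises by osmylation of a C2=C3 alkene anti to the C1 silyl ether.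
3. Ring C is closed at C10–C11: a tertiary C11 radical (hydrogen-atom transfer to an isopropenyl group) adds to the C10 tosylhydrazone of a bicyclo[3.1.1]heptenone, and sulfinate and N2 are then lost. The enabling feature is that C10 is the non-enolizable ring A carbon between the bridgeheads C5 and C9, which a ketene cycloaddition delivers as C=O; C11 is a CMe2; and the C4 side chain is held 1,3-cis to C10 across ring A, so a (Z)-C2=C3 tether reaches it.
4. Rings A and B are formed together by an intramolecular vinylketene–alkene [2+2] of a farnesoate-type acid. The face is controlled by a C6 silyloxy stereocenter that is later oxidized to the C6 ketone.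
5. The acid comes from (E)-3-methylpent-2-en-4-yn-1-ol, methyl 3-methylbut-2-enoate and methacrolein by a catalytic asymmetric vinylogous aldol (C6) and a catalytic asymmetric alkynylation (C1). Ring order: A and B (step 8), then C (step 12).

Key step: step 12

Remark: both five-carbon esters of the target are read as (Z)-2-methylbut-2-enoates (angelates). In steps 3 and 5 the catalyst antipode is the one that gives the stated face of attack. TBS = tert-butyldimethylsilyl, TES = triethylsilyl, Ts = 4-methylbenzenesulfonyl.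

**Route**

Step 1
Reactants: 1 (E)-3-methylpent-2-en-4-yn-1-ol
Product: 2 (E)-3-methylpent-2-en-4-ynal
Conditions: MnO2, CH2Cl2, rt
Reagents that add atoms: none
Why: Allylic alcohol oxidation with MnO2 should stop at the aldehyde and leave the alkyne and the E-alkene untouched.

Step 2
Reactants: 3 methyl 3-methylbut-2-enoate
Product: 4 tert-butyl{[(1Z)-1-methoxy-3-methylbuta-1,3-dien-1-yl]oxy}dimethylsilane
Conditions: LDA, THF, −78 °C; TBSCl, DMPU, −78 °C → rt
Reagents that add atoms: tert-butyldimethylsilyl chloride, CC(C)(C)[Si](C)(C)Cl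
Why: Kinetic γ-deprotonation of the enoate and O-silylation should give the silyl dienol ether (silyl ketene acetal formation).

Step 3
Reactants: 2 (E)-3-methylpent-2-en-4-ynal; 4 silyl dienol ether
Product: 5 methyl (2E,5S,6E)-5-hydroxy-3,7-dimethylnona-2,6-dien-8-ynoate
Conditions: SiCl4, chiral 1,1'-binaphthyl-2,2'-diamine-derived bisphosphoramide (5 mol %), iPr2NEt (10 mol %), CH2Cl2, −78 °C; aq. NaHCO3
Reagents that add atoms: none
Why: In this Lewis-base-activated SiCl4 vinylogous Mukaiyama aldol the dienolate should react at its γ-carbon with the conjugated aldehyde to give the E-enoate, and the chiral silicon cation directs attack to the Si face of the aldehyde, which sets the carbinol (later C6) as 5S.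

Step 4
Reactants: 5 hydroxy ester
Product: 6 methyl (2E,5S,6E)-3,7-dimethyl-5-(triethylsilyloxy)nona-2,6-dien-8-ynoate
Conditions: TESCl, imidazole, CH2Cl2, 0 °C
Reagents that add atoms: triethylsilyl chloride, CC[Si](CC)(CC)Cl
Why: Silylation of the secondary allylic alcohol gives an acid-labile ether that can later be removed beside a TBS ether.

Step 5
Reactants: 6 terminal alkyne; 7 methacrolein
Product: 8 methyl (2E,5S,6E,10S)-10-hydroxy-3,7,11-trimethyl-5-(triethylsilyloxy)dodeca-2,6,11-trien-8-ynoate
Conditions: Me2Zn, ProPhenol ligand (20 mol %), Ph3PO (40 mol %), 7 (3 equiv), toluene, 0 → 4 °C; aq. NH4Cl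
Reagents that add atoms: none
Why: Catalytic asymmetric addition of the zinc alkynylide to the enal (dinuclear zinc ProPhenol alkynylation) should be reagent-controlled, Re-face attack giving the 10S carbinol (later C1), with no influence expected from the remote C5 center.

Step 6
Reactants: 8 propargylic alcohol
Product: 9 methyl (2E,5S,6E,10S)-10-(tert-butyldimethylsilyloxy)-3,7,11-trimethyl-5-(triethylsilyloxy)dodeca-2,6,11-trien-8-ynoate
Conditions: TBSCl, imidazole, DMF, rt
Reagents that add atoms: tert-butyldimethylsilyl chloride, CC(C)(C)[Si](C)(C)Cl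
Why: Silylation gives the more robust ether at C1, which must outlast removal of the TES group.

Step 7
Reactants: 9 methyl ester
Product: 10 (2E,5S,6E,10S)-10-(tert-butyldimethylsilyloxy)-3,7,11-trimethyl-5-(triethylsilyloxy)dodeca-2,6,11-trien-8-ynoic acid
Conditions: LiOH·H2O, THF/MeOH/H2O, 0 °C → rt; then aq. NaH2PO4 (pH 5)
Reagents that add atoms: lithium hydroxide, [Li+].[OH-]
Why: Saponification of the methyl ester should proceed without loss of the secondary silyl ethers when the acidification is buffered.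

Step 8
Reactants: 10 trienynoic acid
Product: 13 (4S)-7-[(3S)-3-(tert-butyldimethylsilyloxy)-4-methylpent-4-en-1-yn-1-yl]-7-methyl-2-methylidene-4-(triethylsilyloxy)bicyclo[3.1.1]heptan-6-one, via acid chloride 11 (not isolated), via vinylketene 12 (not isolated)
Conditions: 1-chloro-N,N,2-trimethylprop-1-en-1-amine, CH2Cl2, 0 °C → rt; then slow addition to Et3N, toluene, 110 °C (high dilution)
Reagents that add atoms: none
Why: Neutral acid chloride formation and 1,4-dehydrochlorination give the vinylketene, whose intramolecular thermal ketene–alkene [2+2] cycloaddition (carbonyl carbon to the less substituted C5, crossed mode) should close rings A and B at once; the E-alkene puts the C4 methyl over the three-carbon bridge and the alkynyl toward the new carbonyl, and A(1,3) strain with the cis C4 methyl keeps the C6–H bond in the alkene plane so that the ketene adds anti to the silyloxy group, which sets C4, C5 and C9 from C6.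

Step 9
Reactants: 13 alkynyl ketone
Product: 14 (4S)-7-[(1Z,3R)-3-(tert-butyldimethylsilyloxy)-4-methylpenta-1,4-dien-1-yl]-7-methyl-2-methylidene-4-(triethylsilyloxy)bicyclo[3.1.1]heptan-6-one
Conditions: H2 (1 atm), Pd/CaCO3 poisoned with Pb(OAc)2, quinoline, EtOAc, rt
Reagents that add atoms: none
Why: Syn semihydrogenation of the internal alkyne on the poisoned palladium catalyst should give the (Z)-alkene before the 1,1-disubstituted alkenes react (the C1 descriptor changes to R only through the priority switch).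

Step 10
Reactants: 14 ketone
Product: 16 N'-{(4S)-7-[(1Z,3R)-3-(tert-butyldimethylsilyloxy)-4-methylpenta-1,4-dien-1-yl]-4-hydroxy-7-methyl-2-methylidenebicyclo[3.1.1]heptan-6-ylidene}-4-methylbenzenesulfonohydrazide, via silyl ether tosylhydrazone 15 (not isolated)
Conditions: TsNHNH2, EtOH, 50 °C; then PPTS, MeOH, rt
Reagents that add atoms: 4-methylbenzenesulfonohydrazide, Cc1ccc(cc1)S(=O)(=O)NN
Why: Hydrazone condensation at the only carbonyl (the strained cyclobutanone) followed by acid methanolysis of the secondary TES ether should leave the TBS ether in place; masking C10 before C6 is oxidized avoids a cleavage-prone non-enolizable 1,3-diketone.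

Step 11
Reactants: 16 hydroxy tosylhydrazone
Product: 18 N'-{7-[(1Z,3R)-3-(tert-butyldimethylsilyloxy)-4-methylpenta-1,4-dien-1-yl]-4,7-dimethyl-2-oxobicyclo[3.1.1]hept-3-en-6-ylidene}-4-methylbenzenesulfonohydrazide, via unconjugated ketone 17 (not isolated)
Conditions: SO3·pyridine, DMSO, iPr2NEt, CH2Cl2, 0 °C; then DBU, rt
Reagents that add atoms: none
Why: Parikh–Doering oxidation (activated DMSO, which leaves sulfonamide-type N–H groups alone) gives the C6 ketone, and base-mediated migration of the exocyclic alkene through the dienolate should give the conjugated enone; the bridgehead C5 cannot enolize, so nothing epimerizes and the C6 control element is spent.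

Step 12
Reactants: 18 enone tosylhydrazone
Product: 21 (humulane locants) C1-O-TBS ether of the tricyclic 2,3-ene: 5-(tert-butyldimethylsilyloxy)-2,6,6,9-tetramethyltricyclo[5.4.0.0(2,8)]undeca-3,9-dien-11-one, via sulfonyl hydrazide 19 (not isolated), via alkyl diazene 20 (not isolated)
Conditions: Fe(acac)3 (30 mol %), PhSiH3, EtOH/THF, 60 °C; then Et3N, 80 °C
Reagents that add atoms: none
Why: Hydrogen-atom transfer from the iron hydride to the CH2 terminus of the isopropenyl group gives the tertiary C11 radical, which adds to the C10 carbon of the C=N bond; the sulfonylhydrazinyl radical is reduced to hydrazide 19, Et3N then expels sulfinate, and the monoalkyl diazene 20 loses N2 with formation of the C10–H bond (Wolff–Kishner-type end). The closest known reaction type is the MHAT-initiated reductive alkylation of alkenes with ketone sulfonylhydrazones as traceless radical acceptors. Ring C is closed in the 7-exo-trig mode on the exocyclic C=N bond, which completes the bicyclo[4.1.1]octene subunit. The only new stereocenter, C10, is fixed by the tether: C11 can reach C10 only on the face turned toward C4 (1,3-cis across ring A), so hydrogen necessarily ends on the enone side. The step needs chemoselective hydrogen transfer to the 1,1-disubstituted alkene, which is secured because the ring B alkene is an electron-poor enone by then and the (Z)-1,2-disubstituted alkene accepts hydrogen atoms slowly. It also needs cyclization to outrun reduction of the radical, which the (Z)-alkene and the quaternary C4 favor by leaving only three rotatable bonds in the tether.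

Step 13
Reactants: 21 tricyclic dienone
Product: 22 5-(tert-butyldimethylsilyloxy)-3,4-dihydroxy-2,6,6,9-tetramethyltricyclo[5.4.0.0(2,8)]undec-9-en-11-one (C2-OH and C3-OH cis to each other, trans to C1-O)
Conditions: OsO4 (5 mol %), NMO, acetone/H2O, rt
Reagents that add atoms: osmium tetroxide, O=[Os](=O)(=O)=O; N-methylmorpholine N-oxide, C[N+]1([O-])CCOCC1; water, O
Why: Catalytic syn-dihydroxylation should take the electron-rich C2=C3 alkene and not the hindered enone, from the face anti to the allylic C1 silyloxy group (the usual sense for osmylation of allylic ethers), which sets C2 and C3.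

Step 14
Reactants: 22 diol silyl ether
Product: 23 3,4,5-trihydroxy-2,6,6,9-tetramethyltricyclo[5.4.0.0(2,8)]undec-9-en-11-one
Conditions: TBAF, AcOH, THF, 0 °C → rt
Reagents that add atoms: none
Why: Buffered fluoride desilylation frees the C1 hydroxyl; no center is epimerizable because C5 is a bridgehead.

Step 15
Reactants: 23 triol
Product: 24 3,5-dihydroxy-2,6,6,9-tetramethyl-4-(triethylsilyloxy)tricyclo[5.4.0.0(2,8)]undec-9-en-11-one (C2-O-TES)
Conditions: TESCl, imidazole, CH2Cl2, −40 °C
Reagents that add atoms: triethylsilyl chloride, CC[Si](CC)(CC)Cl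
Why: Selective silylation should occur at C2–OH, the only hydroxyl not next to a quaternary carbon, and gives a protecting group that cannot migrate as an acetate would.

Step 16
Reactants: 24 1,3-diol
Product: 25 C1,C3-bis[(Z)-2-methylbut-2-enoate] of 24
Conditions: angelic acid, 2,4,6-trichlorobenzoyl chloride, Et3N, toluene, rt; then 24, 80 °C
Reagents that add atoms: angelic acid, C/C=C(/C)C(=O)O
Why: Yamaguchi-type mixed anhydride esterification without a nucleophilic catalyst is the usual way to acylate hindered secondary alcohols with angelic acid while keeping the Z geometry.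

Step 17
Reactants: 25 bis-angelate silyl ether
Product: 26 C2-hydroxy C1,C3-bis-angelate
Conditions: HF·pyridine, THF/pyridine, 0 °C
Reagents that add atoms: none
Why: Acidic fluoride desilylation removes the TES group without the acyl migration that basic fluoride could cause.

Step 18
Reactants: 26 hydroxy bis-angelate
Product: 27 target, (1S,2R,3S,4R,5R,9R,10S in humulane locants)-4-acetoxy-2,6,6,9-tetramethyl-11-oxotricyclo[5.4.0.0(2,8)]undec-9-ene-3,5-diyl bis[(Z)-2-methylbut-2-enoate]
Conditions: Ac2O, Et3N, DMAP (cat.), CH2Cl2, rt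
Reagents that add atoms: acetic anhydride, CC(=O)OC(C)=O
Why: DMAP-catalyzed acetylation of the last free hydroxyl completes the triester; no stereocenter is touched.

**Compound list**

1 | (E)-3-methylpent-2-en-4-yn-1-ol | C#C/C(C)=C/CO | starting material
2 | (E)-3-methylpent-2-en-4-ynal | C#C/C(C)=C/C=O | intermediate
3 | methyl 3-methylbut-2-enoate | COC(=O)C=C(C)C | starting material
4 | tert-butyl{[(1Z)-1-methoxy-3-methylbuta-1,3-dien-1-yl]oxy}dimethylsilane | CO/C(O[Si](C)(C)C(C)(C)C)=C/C(C)=C | intermediate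
5 | methyl (2E,5S,6E)-5-hydroxy-3,7-dimethylnona-2,6-dien-8-ynoate | COC(=O)/C=C(\C)C[C@H](O)/C=C(\C)C#C | intermediate
6 | methyl (2E,5S,6E)-3,7-dimethyl-5-(triethylsilyloxy)nona-2,6-dien-8-ynoate | COC(=O)/C=C(\C)C[C@H](O[Si](CC)(CC)CC)/C=C(\C)C#C | intermediate
7 | methacrolein (2-methylprop-2-enal) | CC(=C)C=O | starting material
8 | methyl (2E,5S,6E,10S)-10-hydroxy-3,7,11-trimethyl-5-(triethylsilyloxy)dodeca-2,6,11-trien-8-ynoate | COC(=O)/C=C(\C)C[C@H](O[Si](CC)(CC)CC)/C=C(\C)C#C[C@@H](O)C(C)=C | intermediate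
9 | methyl (2E,5S,6E,10S)-10-(tert-butyldimethylsilyloxy)-3,7,11-trimethyl-5-(triethylsilyloxy)dodeca-2,6,11-trien-8-ynoate | COC(=O)/C=C(\C)C[C@H](O[Si](CC)(CC)CC)/C=C(\C)C#C[C@@H](O[Si](C)(C)C(C)(C)C)C(C)=C | intermediate
10 | (2E,5S,6E,10S)-10-(tert-butyldimethylsilyloxy)-3,7,11-trimethyl-5-(triethylsilyloxy)dodeca-2,6,11-trien-8-ynoic acid | OC(=O)/C=C(\C)C[C@H](O[Si](CC)(CC)CC)/C=C(\C)C#C[C@@H](O[Si](C)(C)C(C)(C)C)C(C)=C | intermediate
11 | acid chloride of 10 | ClC(=O)/C=C(\C)C[C@H](O[Si](CC)(CC)CC)/C=C(\C)C#C[C@@H](O[Si](C)(C)C(C)(C)C)C(C)=C | intermediate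
12 | (5S,6E,10S)-10-(tert-butyldimethylsilyloxy)-7,11-dimethyl-3-methylidene-5-(triethylsilyloxy)dodeca-1,6,11-trien-8-yn-1-one (vinylketene) | O=C=CC(=C)C[C@H](O[Si](CC)(CC)CC)/C=C(\C)C#C[C@@H](O[Si](C)(C)C(C)(C)C)C(C)=C | intermediate
13 | (4S)-7-[(3S)-3-(tert-butyldimethylsilyloxy)-4-methylpent-4-en-1-yn-1-yl]-7-methyl-2-methylidene-4-(triethylsilyloxy)bicyclo[3.1.1]heptan-6-one; 4-O-TES on the side of the C6 carbonyl bridge, alkynyl on C7 pointing to C6, 7-methyl over the C2–C4 bridge | O=C1[C@@H]2C(=C)C[C@H](O[Si](CC)(CC)CC)[C@H]1[C@]2(C)C#C[C@@H](O[Si](C)(C)C(C)(C)C)C(C)=C | intermediate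
14 | (4S)-7-[(1Z,3R)-3-(tert-butyldimethylsilyloxy)-4-methylpenta-1,4-dien-1-yl]-7-methyl-2-methylidene-4-(triethylsilyloxy)bicyclo[3.1.1]heptan-6-one | O=C1[C@@H]2C(=C)C[C@H](O[Si](CC)(CC)CC)[C@H]1[C@]2(C)/C=C\[C@@H](O[Si](C)(C)C(C)(C)C)C(C)=C | intermediate
15 | tosylhydrazone of 14 (C=N geometry not defined) | Cc1ccc(cc1)S(=O)(=O)NN=C1[C@@H]2C(=C)C[C@H](O[Si](CC)(CC)CC)[C@H]1[C@]2(C)/C=C\[C@@H](O[Si](C)(C)C(C)(C)C)C(C)=C | intermediate
16 | N'-{(4S)-7-[(1Z,3R)-3-(tert-butyldimethylsilyloxy)-4-methylpenta-1,4-dien-1-yl]-4-hydroxy-7-methyl-2-methylidenebicyclo[3.1.1]heptan-6-ylidene}-4-methylbenzenesulfonohydrazide | Cc1ccc(cc1)S(=O)(=O)NN=C1[C@@H]2C(=C)C[C@H](O)[C@H]1[C@]2(C)/C=C\[C@@H](O[Si](C)(C)C(C)(C)C)C(C)=C | intermediate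
17 | 4-oxo analogue of 16 (2-methylidene, unconjugated ketone) | Cc1ccc(cc1)S(=O)(=O)NN=C1[C@@H]2C(=C)CC(=O)[C@H]1[C@]2(C)/C=C\[C@@H](O[Si](C)(C)C(C)(C)C)C(C)=C | intermediate
18 | N'-{7-[(1Z,3R)-3-(tert-butyldimethylsilyloxy)-4-methylpenta-1,4-dien-1-yl]-4,7-dimethyl-2-oxobicyclo[3.1.1]hept-3-en-6-ylidene}-4-methylbenzenesulfonohydrazide | Cc1ccc(cc1)S(=O)(=O)NN=C1[C@@H]2C(C)=CC(=O)[C@H]1[C@]2(C)/C=C\[C@@H](O[Si](C)(C)C(C)(C)C)C(C)=C | intermediate
19 | N'-[5-(tert-butyldimethylsilyloxy)-2,6,6,9-tetramethyl-11-oxotricyclo[5.4.0.0(2,8)]undeca-3,9-dien-7-yl]-4-methylbenzenesulfonohydrazide (N on C10) | CC(C)(C)[Si](C)(C)O[C@@H]1C=C[C@@]2(C)[C@@H]3C(=O)C=C(C)[C@H]2[C@]3(NNS(=O)(=O)c4ccc(C)cc4)C1(C)C | intermediate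
20 | 7-diazenyl analogue of 21 (N=NH on C10) | CC(C)(C)[Si](C)(C)O[C@@H]1C=C[C@@]2(C)[C@@H]3C(=O)C=C(C)[C@H]2[C@]3(N=N)C1(C)C | intermediate
21 | 5-(tert-butyldimethylsilyloxy)-2,6,6,9-tetramethyltricyclo[5.4.0.0(2,8)]undeca-3,9-dien-11-one (humulane locants: C1-O-TBS, C2=C3, C6=O, C7=C8) | CC(C)(C)[Si](C)(C)O[C@@H]1C=C[C@@]2(C)[C@@H]3C(=O)C=C(C)[C@H]2[C@@H]3C1(C)C | intermediate
22 | 5-(tert-butyldimethylsilyloxy)-3,4-dihydroxy-2,6,6,9-tetramethyltricyclo[5.4.0.0(2,8)]undec-9-en-11-one | CC(C)(C)[Si](C)(C)O[C@@H]1[C@@H](O)[C@@H](O)[C@@]2(C)[C@@H]3C(=O)C=C(C)[C@H]2[C@@H]3C1(C)C | intermediate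
23 | 3,4,5-trihydroxy-2,6,6,9-tetramethyltricyclo[5.4.0.0(2,8)]undec-9-en-11-one | O[C@@H]1[C@@H](O)[C@@H](O)[C@@]2(C)[C@@H]3C(=O)C=C(C)[C@H]2[C@@H]3C1(C)C | intermediate
24 | 3,5-dihydroxy-2,6,6,9-tetramethyl-4-(triethylsilyloxy)tricyclo[5.4.0.0(2,8)]undec-9-en-11-one | O[C@@H]1[C@@H](O[Si](CC)(CC)CC)[C@@H](O)[C@@]2(C)[C@@H]3C(=O)C=C(C)[C@H]2[C@@H]3C1(C)C | intermediate
25 | 2,6,6,9-tetramethyl-11-oxo-4-(triethylsilyloxy)tricyclo[5.4.0.0(2,8)]undec-9-ene-3,5-diyl bis[(Z)-2-methylbut-2-enoate] | C/C=C(/C)C(=O)O[C@@H]1[C@@H](O[Si](CC)(CC)CC)[C@@H](OC(=O)/C(C)=C\C)[C@@]2(C)[C@@H]3C(=O)C=C(C)[C@H]2[C@@H]3C1(C)C | intermediate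
26 | 4-hydroxy-2,6,6,9-tetramethyl-11-oxotricyclo[5.4.0.0(2,8)]undec-9-ene-3,5-diyl bis[(Z)-2-methylbut-2-enoate] | C/C=C(/C)C(=O)O[C@@H]1[C@@H](O)[C@@H](OC(=O)/C(C)=C\C)[C@@]2(C)[C@@H]3C(=O)C=C(C)[C@H]2[C@@H]3C1(C)C | intermediate
27 | 4-acetoxy-2,6,6,9-tetramethyl-11-oxotricyclo[5.4.0.0(2,8)]undec-9-ene-3,5-diyl bis[(Z)-2-methylbut-2-enoate] (CNP0335415.1) | C/C=C(/C)C(=O)O[C@@H]1[C@@H](OC(C)=O)[C@@H](OC(=O)/C(C)=C\C)[C@@]2(C)[C@@H]3C(=O)C=C(C)[C@H]2[C@@H]3C1(C)C | target

**Step count and risks**

Total step count: 18. Longest linear sequence: 17 steps (1 to 27 through steps 1 and 3–18; step 2 is a one-step side branch).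

Steps most likely to fail:

1. Step 12. Hydrogen transfer to the tertiary radical (net hydrogenation of the isopropenyl group) may outrun the sterically slow 7-exo attack on C10, which is flanked on all sides. The fallback sets out from 18 and comes back at 21. Markovnikov hydrochlorination of the isopropenyl group by cobalt-hydride hydrogen-atom transfer (Co(salen) catalyst, PhSiH3, TsCl, EtOH, rt) should give the tertiary chloride F1, in which the radical precursor is stored. Chlorine abstraction with Bu3SnH and AIBN in benzene at 80 °C under syringe-pump addition then releases the C11 radical as a free chain carrier whose lifetime is set by the stannane concentration, so the ring closure has time to occur. Hydrogen transfer from the stannane to the hydrazinyl radical gives 19, and Et3N at 80 °C carries it through 20 to 21.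

2. Step 8. Oligomerization of the vinylketene may compete, and facial control may erode, because the alkyne-conjugated C4=C5 alkene is a weaker nucleophile than a trialkyl alkene. The fallback sets out from 10 and comes back at 13. Acid chloride 11, made as in step 8, is quenched with pyrrolidine to give the pyrrolidine amide F2. Tf2O and 2,4,6-collidine in 1,2-dichloroethane (0 → 80 °C) should convert it by γ-deprotonation into the vinylketeniminium triflate F3, a cationic ketene equivalent that cannot dimerize and is far more electrophilic. Its intramolecular [2+2] with the same alkene, under the same A(1,3) control, gives the cyclobutaniminium triflate F4, and aqueous NaHCO3 hydrolysis returns ketone 13. A minor C6/core diastereomer can be removed at 13, because C6 is still a stereocenter there.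

3. Step 16. Acylation of the two neopentyl-type secondary hydroxyls may stay incomplete, and the activated angelate may isomerize from Z to E on prolonged heating. The fallback sets out from 24 and comes back at 25. Both hydroxyls are acylated with 2-[bis(2,2,2-trifluoroethoxy)phosphoryl]propanoic acid (DCC, DMAP, CH2Cl2) to give the bis(phosphonopropanoate) F5. A double Z-selective Horner–Wadsworth–Emmons olefination (Still–Gennari conditions: KHMDS, 18-crown-6, THF, −78 °C, then acetaldehyde) then builds both (Z)-2-methylbut-2-enoates in place and gives 25.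

**Further compounds**

F1 | step 12 | N'-{7-[(1Z,3R)-3-(tert-butyldimethylsilyloxy)-4-chloro-4-methylpent-1-en-1-yl]-4,7-dimethyl-2-oxobicyclo[3.1.1]hept-3-en-6-ylidene}-4-methylbenzenesulfonohydrazide | Cc1ccc(cc1)S(=O)(=O)NN=C1[C@@H]2C(C)=CC(=O)[C@H]1[C@]2(C)/C=C\[C@@H](O[Si](C)(C)C(C)(C)C)C(C)(C)Cl
F2 | step 8 | 1-[(2E,5S,6E,10S)-10-(tert-butyldimethylsilyloxy)-3,7,11-trimethyl-5-(triethylsilyloxy)dodeca-2,6,11-trien-8-ynoyl]pyrrolidine | O=C(N1CCCC1)/C=C(\C)C[C@H](O[Si](CC)(CC)CC)/C=C(\C)C#C[C@@H](O[Si](C)(C)C(C)(C)C)C(C)=C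
F3 | step 8 | vinylketeniminium triflate derived from F2 | C(=[N+]1CCCC1)=CC(=C)C[C@H](O[Si](CC)(CC)CC)/C=C(\C)C#C[C@@H](O[Si](C)(C)C(C)(C)C)C(C)=C.[O-]S(=O)(=O)C(F)(F)F
F4 | step 8 | pyrrolidinium (cyclobutaniminium) triflate corresponding to ketone 13 | [N+]1(CCCC1)=C1[C@@H]2C(=C)C[C@H](O[Si](CC)(CC)CC)[C@H]1[C@]2(C)C#C[C@@H](O[Si](C)(C)C(C)(C)C)C(C)=C.[O-]S(=O)(=O)C(F)(F)F
F5 | step 16 | C1,C3-bis{2-[bis(2,2,2-trifluoroethoxy)phosphoryl]propanoate} of 24 (phosphonate α-carbons not defined) | CC(P(=O)(OCC(F)(F)F)OCC(F)(F)F)C(=O)O[C@@H]1[C@@H](O[Si](CC)(CC)CC)[C@@H](OC(=O)C(C)P(=O)(OCC(F)(F)F)OCC(F)(F)F)[C@@]2(C)[C@@H]3C(=O)C=C(C)[C@H]2[C@@H]3C1(C)C
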